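Everything rests on a hidden mirror plane: the two methyl-bearing quaternary carbons C5 and C6a, bridged by C6, are the enantiotopic carbinol carbons of meso cis-1,4-dimethylcyclopent-2-ene-1,4-diol, whose alkene carbons are C1′ of the side chain and ring-fusion C3a. Held as a strained bicyclic phenylboronate, this meso alkene is opened by catalytic enantioselective ring-opening/cross-metathesis with the complete aryl-dodecene side chain. One operation thus fixes both quaternary stereocentres, whose methyl-versus-n-alkyl relationship no substrate control can set, and joins the chain. The vinyl group left behind feeds a Pd(II) cyclisation–carbonylation–lactonisation, and one hydrogenation finishes.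

Key step: step 5

Numbering used: the target is a hexahydrofuro[3,2-b]furan-2-one with O1, C2(=O), C3, C3a (ring-fusion CH), O4, C5 (methyl and side chain), C6, C6a (ring-fusion C–CH3); the side chain is C1′–C12′.

Assumption: the sense in which the chiral Mo catalyst of step 5 tells the two enantiotopic alkene carbons of 11 apart cannot be predicted for this substrate; the (S)-aryloxide is written, and its enantiomer is used if a trial run gives the mirror image of 12.

Step 1
Reactants: 1 11-bromoundec-1-ene; 2 1-(benzyloxy)-4-(chloromethyl)benzene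
Product: 4 1-(benzyloxy)-4-(dodec-11-en-1-yl)benzene, via undec-10-en-1-ylmagnesium bromide 3 (not isolated)
Conditions: 1, Mg, THF, rt to 40 °C; then 2, Li2CuCl4 (3 mol %), THF, −10 °C to rt
Reagents that add atoms: none
Why: Copper-catalysed Kumada-type sp3–sp3 cross-coupling of a primary alkyl Grignard reagent with a benzylic chloride is reliable, tolerates the terminal alkene and the benzyl ether, and creates no stereocentre.

Step 2
Reactants: 5 3-methylcyclopent-2-en-1-one
Product: 8 1,4-dimethylcyclopenta-1,3-diene, via 1,3-dimethylcyclopent-2-en-1-ol 6 (not isolated), via 1,3-dimethylcyclopenta-1,3-diene 7 (not isolated)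
Conditions: MeLi, Et2O, −78 to 0 °C; H2O; then TsOH·H2O (1 mol %), pentane, 0 °C to rt; distil, let equilibrate at rt, use fresh
Reagents that add atoms: methyllithium, [Li]C
Why: 1,2-Addition of methyllithium to the enone and acid-catalysed E1 dehydration of the tertiary allylic alcohol 6 give diene 7, which equilibrates by [1,5]-sigmatropic hydrogen shifts at room temperature with 8, the only tautomer that carries both methyl groups on the diene termini; the tautomer mixture is used as such and no stereocentre is present.

Step 3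
Reactants: 8 1,4-dimethylcyclopenta-1,3-diene (as the tautomer mixture from step 2)
Product: 10 (1R,4S)-1,4-dimethylcyclopent-2-ene-1,4-diol (cis, meso), via (1R,4S)-1,4-dimethyl-2,3-dioxabicyclo[2.2.1]hept-5-ene 9 (not isolated)
Conditions: O2, hν (visible), rose bengal (cat.), thiourea (0.6 equiv), MeOH (5% H2O), −20 °C; chromatography
Reagents that add atoms: dioxygen, O=O
Why: Singlet-oxygen [4+2] cycloaddition (photooxygenation) adds both oxygen atoms suprafacially to the termini of 8, so that the two new quaternary carbinol carbons are necessarily cis (meso), and thiourea reduces the O–O bond of 9 in situ without touching the C–O bonds; the adduct of tautomer 7 is a constitutional isomer that is removed at this stage.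

Step 4
Reactants: 10 (1R,4S)-1,4-dimethylcyclopent-2-ene-1,4-diol
Product: 11 (1R,5S)-1,5-dimethyl-3-phenyl-2,4-dioxa-3-borabicyclo[3.2.1]oct-6-ene (meso)
Conditions: PhB(OH)2 (1.05 equiv), 4 Å MS, toluene, 40 °C
Reagents that add atoms: phenylboronic acid, OB(O)c1ccccc1
Why: Condensation to the cyclic boronic ester is possible only for the cis-1,3-diol, proceeds under neutral conditions that spare the acid-sensitive tertiary allylic alcohols, keeps the mirror plane, and ties the cyclopentene into a strained bicyclo[3.2.1]octene that is primed for ring opening.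

Step 5
Reactants: 11 (1R,5S)-1,5-dimethyl-3-phenyl-2,4-dioxa-3-borabicyclo[3.2.1]oct-6-ene; 4 1-(benzyloxy)-4-(dodec-11-en-1-yl)benzene (3 equiv, excess recovered)
Product: 13 (3S,5R,6Z)-17-[4-(benzyloxy)phenyl]-3,5-dimethylheptadeca-1,6-diene-3,5-diol, via (4R,6S)-4-{(1Z)-12-[4-(benzyloxy)phenyl]dodec-1-en-1-yl}-6-ethenyl-4,6-dimethyl-2-phenyl-1,3,2-dioxaborinane 12 (not isolated)
Conditions: Mo(NAd)(CHCMe2Ph)(2,5-Me2-pyrrolide)2 + (S)-3,3′-dibromo-2′-(TBSO)-octahydro-1,1′-binaphth-2-ol (5 mol % each, chiral monoaryloxide pyrrolide catalyst formed in situ), C6H6, 22 °C, N2 purge; then 30% H2O2, 2 M NaOH, THF, 0 °C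
Reagents that add atoms: none
Why: The Mo alkylidene derived from 4 adds across the strained cis-alkene of 11 on its exo face (anti to the O–B–O bridge) in a [2+2] step, the metallacyclobutane cycloreverts to open the cyclopentene, and the new alkylidene is released by cross-metathesis with a second molecule of 4 as the terminal vinyl group, so that no atom is lost. The closest known reaction type is catalytic asymmetric ring-opening/cross-metathesis of meso norbornenes and meso oxabicyclo[3.2.1]octenes. No ring is closed: the future C3a–C1′ bond of the carbocycle is cleaved, and release of the bicyclo[3.2.1] strain makes the opening irreversible, since re-closure of 12 would rebuild the bridged ring. No new stereocentre is made; the two enantiotopic quaternary carbinol carbons of 11 become C5 and C6a, and their absolute configuration is fixed by the stereogenic Mo centre with its chiral aryloxide, which decides which alkene carbon receives the chain alkylidene. The step needs enantiotopic-site selectivity (catalyst control) and freedom from secondary metathesis, which the fully substituted allylic carbons of 12 should secure by making its alkenes poor substrates; the alkene geometry is immaterial because it is erased in step 7. The oxidative work-up then cleaves the B–O bonds with retention at carbon and frees diol 13.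

Step 6
Reactants: 13 (3S,5R,6Z)-17-[4-(benzyloxy)phenyl]-3,5-dimethylheptadeca-1,6-diene-3,5-diol
Product: 14 (3aS,5R,6aS)-5-{(1Z)-12-[4-(benzyloxy)phenyl]dodec-1-en-1-yl}-5,6a-dimethyltetrahydrofuro[3,2-b]furan-2(3H)-one
Conditions: PdCl2 (10 mol %), CuCl2 (3 equiv), NaOAc (3 equiv), CO (1 atm), AcOH, rt
Reagents that add atoms: carbon monoxide, [C-]#[O+]
Why: In this Pd(II)-mediated hydroxycyclisation–carbonylation–lactonisation (intramolecular alkoxycarbonylation) the hydroxyl on the chain-bearing carbon adds 5-exo to the Pd-bound terminal vinyl group, CO inserts into the primary C–Pd bond and the acyl-palladium is captured by the neighbouring tertiary hydroxyl, which is possible only when the C3a–C3 bond is cis to the C6a–O bond, so that C3a is set (S) by the existing C6a centre through reversible oxypalladation, while the hindered internal Z-alkene should not compete with the monosubstituted one.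

Step 7
Reactants: 14 (3aS,5R,6aS)-5-{(1Z)-12-[4-(benzyloxy)phenyl]dodec-1-en-1-yl}-5,6a-dimethyltetrahydrofuro[3,2-b]furan-2(3H)-one
Product: 15 plakortone N, (3aS,5S,6aS)-5-[12-(4-hydroxyphenyl)dodecyl]-5,6a-dimethyltetrahydrofuro[3,2-b]furan-2(3H)-one
Conditions: H2 (1 atm), 10% Pd/C, EtOAc–EtOH, rt
Reagents that add atoms: none
Why: Heterogeneous catalytic hydrogenation saturates the 1,2-disubstituted alkene and hydrogenolyses the benzyl ether in the same operation, leaves lactone, tetrahydrofuran and all three stereocentres untouched, and so should deliver 15.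

Compound list
1 | 11-bromoundec-1-ene | C=CCCCCCCCCCBr | starting material
2 | 1-(benzyloxy)-4-(chloromethyl)benzene | ClCc1ccc(OCc2ccccc2)cc1 | starting material
3 | undec-10-en-1-ylmagnesium bromide | C=CCCCCCCCCC[Mg]Br | intermediate (not isolated)
4 | 1-(benzyloxy)-4-(dodec-11-en-1-yl)benzene | C=CCCCCCCCCCCc1ccc(OCc2ccccc2)cc1 | intermediate
5 | 3-methylcyclopent-2-en-1-one | CC1=CC(=O)CC1 | starting material
6 | 1,3-dimethylcyclopent-2-en-1-ol (racemic) | CC1=CC(C)(O)CC1 | intermediate (not isolated)
7 | 1,3-dimethylcyclopenta-1,3-diene | CC1=CC(C)=CC1 | intermediate (not isolated)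
8 | 1,4-dimethylcyclopenta-1,3-diene | CC1=CC=C(C)C1 | intermediate
9 | (1R,4S)-1,4-dimethyl-2,3-dioxabicyclo[2.2.1]hept-5-ene (meso) | C[C@]12C[C@](C)(OO1)C=C2 | intermediate (not isolated)
10 | (1R,4S)-1,4-dimethylcyclopent-2-ene-1,4-diol (cis, meso) | C[C@@]1(O)C[C@](C)(O)C=C1 | intermediate
11 | (1R,5S)-1,5-dimethyl-3-phenyl-2,4-dioxa-3-borabicyclo[3.2.1]oct-6-ene (meso) | C[C@]12C[C@](C)(OB(c3ccccc3)O1)C=C2 | intermediate
12 | (4R,6S)-4-{(1Z)-12-[4-(benzyloxy)phenyl]dodec-1-en-1-yl}-6-ethenyl-4,6-dimethyl-2-phenyl-1,3,2-dioxaborinane | C[C@]1(/C=C\CCCCCCCCCCc2ccc(OCc3ccccc3)cc2)C[C@@](C)(C=C)OB(c2ccccc2)O1 | intermediate (not isolated)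
13 | (3S,5R,6Z)-17-[4-(benzyloxy)phenyl]-3,5-dimethylheptadeca-1,6-diene-3,5-diol | C[C@](O)(/C=C\CCCCCCCCCCc1ccc(OCc2ccccc2)cc1)C[C@](C)(O)C=C | intermediate
14 | (3aS,5R,6aS)-5-{(1Z)-12-[4-(benzyloxy)phenyl]dodec-1-en-1-yl}-5,6a-dimethyltetrahydrofuro[3,2-b]furan-2(3H)-one | C[C@]1(/C=C\CCCCCCCCCCc2ccc(OCc3ccccc3)cc2)C[C@]2(C)OC(=O)C[C@@H]2O1 | intermediate
15 | plakortone N, (3aS,5S,6aS)-5-[12-(4-hydroxyphenyl)dodecyl]-5,6a-dimethyltetrahydrofuro[3,2-b]furan-2(3H)-one | C[C@]1(CCCCCCCCCCCCc2ccc(O)cc2)C[C@]2(C)OC(=O)C[C@@H]2O1 | target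

Total step count: 7. Longest linear sequence: 6 steps (steps 2 to 7, from 5); step 1 is a one-step branch that joins at step 5.

Steps most likely to fail

Step 5. The alkene of 11 is flanked by two fully substituted carbons, so ring opening may be too slow, or the catalyst may discriminate poorly between the two enantiotopic alkene carbons. The fallback sets out from 11 and comes back at 14, with no metathesis. Ozonolysis of 11 (O3, CH2Cl2, −78 °C; Me2S) would give the meso dialdehyde (4R,6S)-4,6-dimethyl-2-phenyl-1,3,2-dioxaborinane-4,6-dicarbaldehyde F1. An asymmetric Horner–Wadsworth–Emmons reaction with (1R,2S,5R)-8-phenylmenthyl bis(2,2,2-trifluoroethyl)phosphonoacetate (KHMDS, 18-crown-6, THF, −78 °C; auxiliary enantiomer chosen by trial), a known way to tell apart the enantiotopic formyl groups of α-oxygenated meso dialdehydes, would give the mono-(Z)-enoate, 8-phenylmenthyl (2Z)-3-[(4S,6R)-6-formyl-4,6-dimethyl-2-phenyl-1,3,2-dioxaborinan-4-yl]prop-2-enoate F2. Transfer of the boron to pinacol (PPTS, MeOH) would free the diol, whose γ-hydroxy (Z)-enoate lactonises with loss of the auxiliary to the butenolide (2R)-2-hydroxy-2-methyl-3-[(2S)-2-methyl-5-oxo-2,5-dihydrofuran-2-yl]propanal F3. DBU would then close the tetrahydrofuran by a reversible oxa-Michael addition that funnels to the cis-fused (3aS,5R,6aS)-5,6a-dimethyl-2-oxohexahydrofuro[3,2-b]furan-5-carbaldehyde F4. The chain would come from 1-(benzyloxy)-4-(11-bromoundecyl)benzene F5 (4-(benzyloxy)phenylmagnesium bromide, 1,11-dibromoundecane in excess, Li2CuCl4), converted with PPh3 into {11-[4-(benzyloxy)phenyl]undecyl}triphenylphosphonium bromide F6. A Wittig reaction of F4 with the ylide of F6 (NaHMDS, THF, −78 °C) would give 14.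

Step 6. Oxypalladation may take place at the internal alkene, Pd(II) in acetic acid may ionise the tertiary allylic alcohols, or β-hydride elimination may outrun CO insertion. The fallback sets out from 13 and comes back at 14, and separates ring closure from carbonylation. Intramolecular alkoxymercuration (Hg(OCOCF3)2, CH2Cl2, 0 °C; then aqueous NaCl), for which monosubstituted alkenes react much faster than hindered 1,2-disubstituted ones, would give the chloromercuriomethyl tetrahydrofuran F7, that is chloro{[(2R,3S,5R)-5-{(1Z)-12-[4-(benzyloxy)phenyl]dodec-1-en-1-yl}-3-hydroxy-3,5-dimethyloxolan-2-yl]methyl}mercury, with CH2HgCl cis to the 3-hydroxyl as in halo-etherifications of pent-4-ene-1,3-diols. Pd-catalysed carbonylation of the C–Hg bond (Li2PdCl4 cat., CuCl2, CO 1 atm, THF, rt), with capture of the acyl-palladium by the neighbouring tertiary hydroxyl, would give 14.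

Step 7. Hydrogenolysis of the tertiary allylic C5–O bond on palladium may compete with saturation of the alkene and open the tetrahydrofuran ring. The fallback sets out from 14 and comes back at 15. Diimide reduction (TsNHNH2, NaOAc, DME–H2O, reflux), which cannot cleave C–O bonds, would give the saturated benzyl ether (3aS,5S,6aS)-5-{12-[4-(benzyloxy)phenyl]dodecyl}-5,6a-dimethyltetrahydrofuro[3,2-b]furan-2(3H)-one F8. Hydrogenolysis of the benzyl ether alone (H2, Pd/C, EtOAc, rt) would then give 15.

Further compounds
F1 | step 5 | (4R,6S)-4,6-dimethyl-2-phenyl-1,3,2-dioxaborinane-4,6-dicarbaldehyde (meso) | C[C@]1(C=O)C[C@@](C)(C=O)OB(c2ccccc2)O1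
F2 | step 5 | (1R,2S,5R)-5-methyl-2-(2-phenylpropan-2-yl)cyclohexyl (2Z)-3-[(4S,6R)-6-formyl-4,6-dimethyl-2-phenyl-1,3,2-dioxaborinan-4-yl]prop-2-enoate | C[C@]1(C=O)C[C@@](C)(/C=C\C(=O)O[C@@H]3C[C@H](C)CC[C@H]3C(C)(C)c4ccccc4)OB(c2ccccc2)O1
F3 | step 5 | (2R)-2-hydroxy-2-methyl-3-[(2S)-2-methyl-5-oxo-2,5-dihydrofuran-2-yl]propanal | C[C@](O)(C=O)C[C@]1(C)OC(=O)C=C1
F4 | step 5 | (3aS,5R,6aS)-5,6a-dimethyl-2-oxohexahydrofuro[3,2-b]furan-5-carbaldehyde | C[C@]1(C=O)C[C@]2(C)OC(=O)C[C@@H]2O1
F5 | step 5 | 1-(benzyloxy)-4-(11-bromoundecyl)benzene | BrCCCCCCCCCCCc1ccc(OCc2ccccc2)cc1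
F6 | step 5 | {11-[4-(benzyloxy)phenyl]undecyl}triphenylphosphonium bromide | [Br-].c1ccc(cc1)[P+](c1ccccc1)(c1ccccc1)CCCCCCCCCCCc1ccc(OCc2ccccc2)cc1
F7 | step 6 | chloro{[(2R,3S,5R)-5-{(1Z)-12-[4-(benzyloxy)phenyl]dodec-1-en-1-yl}-3-hydroxy-3,5-dimethyloxolan-2-yl]methyl}mercury | C[C@]1(/C=C\CCCCCCCCCCc2ccc(OCc3ccccc3)cc2)C[C@](C)(O)[C@H](C[Hg]Cl)O1
F8 | step 7 | (3aS,5S,6aS)-5-{12-[4-(benzyloxy)phenyl]dodecyl}-5,6a-dimethyltetrahydrofuro[3,2-b]furan-2(3H)-one | C[C@]1(CCCCCCCCCCCCc2ccc(OCc3ccccc3)cc2)C[C@]2(C)OC(=O)C[C@@H]2O1
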